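**Numbering used throughout:** 1 diacetone mannose, 2 its anomeric chloride, 3 furanoid glycal alcohol, 4 its silyl ether, 5 vinyl bromide, 6 and 7 the lithio and chlorozinc glycals, 8 vinyl glycal (diene), 9 but-3-yn-2-one, 10 cycloadduct, 11 aryl ketone, 12 (R)-carbinol, 13 angelic acid, 14 mixed anhydride, 15 angelate, 16 diol, 17 primary silyl ether, 18 ketone, 19 methylene compound, 20 C3 alcohol, 21 C3 acetate, 22 allylic alcohol, 23 target.

## Analysis of the target

The target 23 is a 2,3-dihydro-1-benzofuran (O1, C2, C3, C3a, C4 to C7, C7a) whose benzene ring carries one further substituent, a 1-(angeloyloxy)ethyl group on C5, para to the ring oxygen on C7a. C2 bears a 3-oxoprop-1-en-2-yl group (an α-substituted acrolein) and C3 an acetoxy group; the two are cis on the five-membered ring and both centres are R. The third stereocentre, the R-configured carbinol carbon of the C5 side chain, is insulated from the ring pair by the arene, so it needs a reagent-controlled step. The C3 acetate is benzylic, activated by the ortho oxygen and anti to the C2–H, so acid or base can turn the dihydrofuran into an aromatic benzofuran; the cis arrangement is also the less stable one. The enal is a Michael acceptor and would be trapped as a five-membered hemiacetal by a free C3 hydroxyl. The angelate isomerises to the tiglate under nucleophilic conditions, and the side-chain ester sits on a p-alkoxybenzylic carbon that ionises in strong acid. The difficulty is therefore less the skeleton than the order in which three differently acylated or oxidised oxygens are revealed under nearly neutral conditions. The plan rests on two correspondences: O1–C2–C3 with its cis substituents, plus the two side-chain carbons on C2, is O4–C4–C3 and C5–C6 of a D-mannofuranose; and the para relation between O1 on C7a and the acyl-bearing C5 is the pattern written by a 2-alkoxydiene and an alkynyl ketone in a [4+2] cycloaddition.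

## Retrosynthetic reasoning

**Aldehyde last (23 to 22).** The C–H and O–H bonds of the primary allylic carbinol are the last to be changed. The enal is the most fragile group, and once it exists next to the C3 acetate any base or acid can aromatise the five-membered ring. The forward reaction must be a neutral, fast alcohol oxidation that does not touch the two esters.

**Acetate before aldehyde, silyl ether before acetate (22 to 21 to 20 to 19).** The O–acetyl bond at C3 and the O–Si bond at the primary carbon are cut. The acetate must be on C3 before the aldehyde appears, because a free C3 hydroxyl would close onto the aldehyde. It cannot be there earlier, because a C3 acetate β to the side-chain ketone 18 would be eliminated. C3 therefore carries a silyl ether through the ketone stage, and 19 holds two silyl ethers of different acid stability so that the one on C3 can be exchanged first.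

**Methylene carbon (19 to 18 to 17 to 16 to 15).** The C=CH2 bond is cut; this is the only side-chain carbon that the sugar does not supply. The ketone 18 comes from the secondary hydroxyl of diol 16 after the primary one is silylated (17), and 16 comes from the dioxolane of 15. The forward methylenation must be non-basic, since the ketone has an epimerisable α-centre (C2) and a β-oxygen (C3).

**Side-chain ester and carbinol (15 to 12 plus 13, 12 to 11).** The acyl–oxygen bond of the angelate is cut to alcohol 12 and acid 13, the latter activated as the mixed anhydride 14, so the carbinol configuration is not at risk in the esterification. The carbinol C–H bond is traced to the aryl methyl ketone 11 by an enantioselective reduction. This is done before any second ketone exists in the molecule.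

**Benzene ring (11 to 8 plus 9).** After formal addition of H2, which leads back to the cyclohexadiene 10, the ring is cut at C3a–C4 and C5–C6. This returns the diene C3a=C7a–C7=C6 of the vinyl glycal 8 and the alkynyl ketone 9. The cut is made here because it is the only one that leaves C2, C3 and the side chain as an intact sugar fragment and places the acetyl group by the inherent polarisation of the two partners. The forward step must form two C–C bonds regioselectively and then remove two hydrogens without losing the C3 oxygen.

**Vinyl group (8 to 4 plus 5).** The sp2–sp2 bond C7a–C7 is cut to the alkenylzinc 7, made from 4 through the lithio compound 6, and the vinyl halide 5. C1 of a glycal is the one position that can be deprotonated directly.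

**Glycal (4 to 3 to 2 to 1).** The C1=C2 double bond of 3 is traced to reductive elimination of the anomeric chloride 2 with loss of the 2,3-acetonide, which at the same time frees the C3 hydroxyl that is silylated in 4. The chloride 2 is made from the commercial diacetonide 1. C3, C4 and C5 of 1 become C3, C2 and the carbinol carbon of 16, and they are never touched.

## Alternatives that were turned down

**Alternative 1:** The bond between C2 and the future methylene-bearing carbon is made while that carbon is tethered to the C3 oxygen. In the forward step (3R)-5-bromo-2,3-dihydro-1-benzofuran-3-yl 2-diazo-2-(diethoxyphosphoryl)acetate A1 is decomposed with Rh2(OAc)4. The carbenoid inserts into the C2–H bond cis to the ester oxygen and gives the cis-fused phosphono γ-lactone A2.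
- For: the tether enforces the cis relation, the C2–H of A1 is activated by O1, and a phosphonate olefination on A2 would later bring in the methylene group. On the cis relation and on step count to the bicyclic core it is at least as strong as the chosen route.
- Against: the lactone of A2 is not a ring of the target. Opening A2 gives the C3 hydroxyl and the three-carbon unit as a pair that recloses at the aldehyde level, so the same protecting-group sequence is needed as here. The carbenoid can also attack the lone pair of O1, add to the benzene ring or insert at C3–H. The R configuration at C3 of A1 needs its own asymmetric step. The C5 side chain must still be grown from the bromide of A2 in the presence of a lactone or acrylate.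
- Comparison: the chosen strategy takes both ring stereocentres from the sugar with no selectivity question and delivers the C5 acetyl group in the ring-forming step.

**Alternative 2:** The C2–C3 bond is cut. In the forward step 5-bromo-2-(propa-1,2-dien-1-yloxy)benzaldehyde A3 is treated with a copper–boryl species made from CuCl, NaOtBu, a chiral bisphosphine and B2pin2. Borylcupration of the terminal allene double bond gives a 2-boryl allylcopper, which attacks the aldehyde through its oxygen-bearing carbon and gives (2R,3R)-5-bromo-2-[1-(4,4,5,5-tetramethyl-1,3,2-dioxaborolan-2-yl)ethenyl]-2,3-dihydro-1-benzofuran-3-ol A4.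
- For: one catalytic step forms the ring and both stereocentres of A4 and leaves a boron handle on the carbon that must become the formyl-bearing alkene carbon. A3 is close to commercial material. In step economy and in its use of catalysis this route is stronger than the chosen one.
- Against: copper–boryl species also add directly to aldehydes. The cis isomer A4 requires one allylcopper geometry in a transition state constrained by a three-atom tether, so diastereo- and enantiocontrol both rest on the ligand. The alkenyl boronate of A4 needs a one-carbon homologation next to a benzylic alcohol, and the bromide of A4 must still be turned into the acylated carbinol.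
- Comparison: the chosen strategy offers fixed absolute and relative configuration at C2 and C3 and has the oxygenated carbon of the future aldehyde in place from the start.

**Alternative 3:** The O1–C2 bond is made by contraction of a chroman. In the forward step (3R,4R)-6-acetyl-3-hydroxy-2,2-dimethyl-3,4-dihydro-2H-chromen-4-yl acetate A5 is treated with Tf2O and a hindered pyridine. O1 displaces the triflate from the rear, the O1–C(CH3)2 bond breaks, and loss of a methyl proton gives (2R,3R)-5-acetyl-2-(prop-1-en-2-yl)-2,3-dihydro-1-benzofuran-3-yl acetate A6.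
- For: A5 should be reachable in few steps through an asymmetric dihydroxylation (OsO4 with a cinchona ligand). A6 already carries the C3 acetate, the C5 acetyl group and the cis configuration, the latter by inversion at the carbinol carbon of the cis-configured A5. This is clearly the shortest route, and on step economy it is stronger.
- Against: O1 of A5 is para to an acetyl group and is a weak nucleophile. A hydride shift from C4 and plain elimination compete with the oxygen shift. The tertiary cation can also lose the C2 proton, giving an enol ether that aromatises. After A6 the isopropenyl methyl group must be oxidised to the aldehyde by a late allylic C–H oxidation, either in the presence of the allylic methyl groups of the angelate or before a ketone reduction that would then have to spare an enal.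
- Comparison: the chosen strategy avoids a cationic step at a position that aromatises easily and avoids any late C–H oxidation, because the aldehyde carbon enters as an oxygenated sugar carbon.

Key step: step 5

## Route

Remark: 1 is taken as the commercial double acetonide that D-mannose gives with acetone.
Remark: the configuration at C3a of the transient adduct 10 is left unassigned, since the same step erases it.

Step 1
Reactants: 1 2,3:5,6-di-O-isopropylidene-α-D-mannofuranose
Product: 2 2,3:5,6-di-O-isopropylidene-α-D-mannofuranosyl chloride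
Conditions: PPh3, CCl4, THF, reflux
Reagents that add atoms: carbon tetrachloride, ClC(Cl)(Cl)Cl
Why: Appel chlorination of the lactol hydroxyl through its oxyphosphonium salt; the configuration at C1 does not matter because C1 becomes sp2 in step 2.

Step 2
Reactants: 2 2,3:5,6-di-O-isopropylidene-α-D-mannofuranosyl chloride
Product: 3 1,4-anhydro-2-deoxy-5,6-O-isopropylidene-D-arabino-hex-1-enitol
Conditions: Li, NH3 (l), THF, −78 °C; then NH4Cl
Reagents that add atoms: none
Why: Two-electron reduction of the C1–Cl bond gives a C1 carbanion that expels the acetal oxygen on C2 (reductive β-elimination); the hemiketal alkoxide left on O3 collapses, so the enol ether C1=C2 and the free C3 hydroxyl appear while C3, C4 and C5 stay untouched.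

Step 3
Reactants: 3 1,4-anhydro-2-deoxy-5,6-O-isopropylidene-D-arabino-hex-1-enitol
Product: 4 1,4-anhydro-3-O-(tert-butyldimethylsilyl)-2-deoxy-5,6-O-isopropylidene-D-arabino-hex-1-enitol
Conditions: TBSCl, imidazole, DMF, 0 °C → rt
Reagents that add atoms: tert-butyl(chloro)dimethylsilane, CC(C)(C)[Si](C)(C)Cl
Why: Standard O-silylation of the crude allylic alcohol; the silyl ether is a poor leaving group, which keeps the allylic C3–O bond from ionising, and it tolerates the alkyllithium of step 4.

Step 4
Reactants: 4 1,4-anhydro-3-O-(tert-butyldimethylsilyl)-2-deoxy-5,6-O-isopropylidene-D-arabino-hex-1-enitol; 5 vinyl bromide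
Product: 8 1,4-anhydro-3-O-(tert-butyldimethylsilyl)-2-deoxy-5,6-O-isopropylidene-1-C-vinyl-D-arabino-hex-1-enitol, via 1-lithio glycal 6 (not isolated), via glycal-1-ylzinc chloride 7 (not isolated)
Conditions: tBuLi, THF, −78 → 0 °C; ZnCl2, THF, 0 °C → rt; 5 (1 M in THF), Pd(PPh3)4 (5 mol %), rt; Et3N-deactivated silica
Reagents that add atoms: none
Why: tBuLi removes the vinylic C1–H next to the ring oxygen, the most acidic C–H of 4, ZnCl2 turns 6 into the alkenylzinc 7, and Negishi coupling at zerovalent palladium joins C1 to the vinyl carbon of 5; no stereocentre is involved.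

Step 5
Reactants: 8 1,4-anhydro-3-O-(tert-butyldimethylsilyl)-2-deoxy-5,6-O-isopropylidene-1-C-vinyl-D-arabino-hex-1-enitol; 9 but-3-yn-2-one
Product: 11 1-{(2R,3R)-3-[(tert-butyldimethylsilyl)oxy]-2-[(4R)-2,2-dimethyl-1,3-dioxolan-4-yl]-2,3-dihydro-1-benzofuran-5-yl}ethan-1-one, via 1,4-cyclohexadiene adduct 10 (not isolated)
Conditions: 9 (2.5 equiv), BHT (cat.), toluene, 85 °C, sealed tube, base-washed glass; evaporate; DDQ (1.1 equiv), toluene, 0 °C → rt
Reagents that add atoms: none
Why: This is a thermal normal-demand Diels–Alder reaction between the 2-alkoxy-1,3-diene of 8 (C3a=C7a–C7=C6 in benzofuran numbering) and the electron-poor alkyne 9; the closest known reaction type is the cycloaddition of 1-vinyl glycals and other 2-alkoxydienes with acetylenic ketones and esters followed by quinone dehydrogenation. The oxygen on C7a raises the HOMO and puts its largest coefficient on C3a, which pairs with the unsubstituted β-carbon of the ynone, so C3a–C4 and C5–C6 form in a concerted but asynchronous way and the acetyl group lands on C5, para to C7a. The six-membered ring is closed by this suprafacial [4+2] cycloaddition of two separate components and not by cyclisation of a chain, so no exo or endo ring-closure rule applies. The only new stereocentre, C3a of 10, is set by approach of the alkyne to the diene face opposite the C3 silyloxy and C2 dioxolanyl groups and is of no consequence. DDQ abstracts the doubly allylic hydride at C6 to give a cation stabilised by O1 through C7a, and loss of the C3a proton forms the benzene ring and erases that centre. C2 and C3 are spectators and keep the cis (2R,3R) arrangement of the sugar. The step needs regioselectivity (acetyl on C5 and not C6), which the donor oxygen on C7a and the preference for joining the substituted terminus C3a to the unsubstituted alkyne carbon provide. It also needs dehydrogenation to win over loss of silanol, which neutral acid-free conditions and the poor leaving-group ability of the silyloxy group provide.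

Step 6
Reactants: 11 1-{(2R,3R)-3-[(tert-butyldimethylsilyl)oxy]-2-[(4R)-2,2-dimethyl-1,3-dioxolan-4-yl]-2,3-dihydro-1-benzofuran-5-yl}ethan-1-one
Product: 12 (1R)-1-{(2R,3R)-3-[(tert-butyldimethylsilyl)oxy]-2-[(4R)-2,2-dimethyl-1,3-dioxolan-4-yl]-2,3-dihydro-1-benzofuran-5-yl}ethan-1-ol
Conditions: (S)-2-methyl-CBS-oxazaborolidine (10 mol %), BH3·SMe2, THF, −20 °C; MeOH
Reagents that add atoms: none
Why: Corey–Bakshi–Shibata reduction; the ketone binds the ring boron with its aryl group away from the catalyst and takes hydride from the nitrogen-bound borane on the face that gives the R carbinol, as acetophenones do with the S catalyst. Control is by the reagent, since the ring stereocentres are remote.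

Step 7
Reactants: 12 (1R)-1-{(2R,3R)-3-[(tert-butyldimethylsilyl)oxy]-2-[(4R)-2,2-dimethyl-1,3-dioxolan-4-yl]-2,3-dihydro-1-benzofuran-5-yl}ethan-1-ol; 13 angelic acid, (2Z)-2-methylbut-2-enoic acid
Product: 15 (1R)-1-{(2R,3R)-3-[(tert-butyldimethylsilyl)oxy]-2-[(4R)-2,2-dimethyl-1,3-dioxolan-4-yl]-2,3-dihydro-1-benzofuran-5-yl}ethyl (2Z)-2-methylbut-2-enoate, via mixed angelic anhydride 14 (not isolated)
Conditions: 13, 2,4,6-Cl3C6H2COCl, Et3N, toluene, rt; then 12, 75 °C
Reagents that add atoms: none
Why: Yamaguchi-type mixed-anhydride esterification; the hindered aroyl carbonyl directs the alcohol to the angeloyl carbon, and leaving out a nucleophilic catalyst avoids the addition–elimination path that turns angelate into tiglate. Only the acyl–oxygen bond forms, so the carbinol keeps its R configuration.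

Step 8
Reactants: 15 (1R)-1-{(2R,3R)-3-[(tert-butyldimethylsilyl)oxy]-2-[(4R)-2,2-dimethyl-1,3-dioxolan-4-yl]-2,3-dihydro-1-benzofuran-5-yl}ethyl (2Z)-2-methylbut-2-enoate
Product: 16 (1R)-1-{(2R,3R)-3-[(tert-butyldimethylsilyl)oxy]-2-[(1R)-1,2-dihydroxyethyl]-2,3-dihydro-1-benzofuran-5-yl}ethyl (2Z)-2-methylbut-2-enoate
Conditions: 80% aq. AcOH, 35 °C
Reagents that add atoms: none
Why: Acid hydrolysis of the terminal dioxolane, the most labile acetal-type group present; acetic acid is weak enough that the hindered secondary silyl ether and the p-alkoxybenzylic ester should not be cleaved or ionised.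

Step 9
Reactants: 16 (1R)-1-{(2R,3R)-3-[(tert-butyldimethylsilyl)oxy]-2-[(1R)-1,2-dihydroxyethyl]-2,3-dihydro-1-benzofuran-5-yl}ethyl (2Z)-2-methylbut-2-enoate
Product: 17 (1R)-1-{(2R,3R)-3-[(tert-butyldimethylsilyl)oxy]-2-[(1R)-2-[(tert-butyldiphenylsilyl)oxy]-1-hydroxyethyl]-2,3-dihydro-1-benzofuran-5-yl}ethyl (2Z)-2-methylbut-2-enoate
Conditions: TBDPSCl (1.05 equiv), imidazole, CH2Cl2, 0 °C
Reagents that add atoms: tert-butyl(chloro)diphenylsilane, CC(C)(C)[Si](Cl)(c1ccccc1)c1ccccc1
Why: The bulky silyl chloride reacts at the primary hydroxyl only; the diphenyl-tert-butylsilyl group is chosen because it outlasts the dimethyl-tert-butylsilyl group under acidic fluoride in step 12.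

Step 10
Reactants: 17 (1R)-1-{(2R,3R)-3-[(tert-butyldimethylsilyl)oxy]-2-[(1R)-2-[(tert-butyldiphenylsilyl)oxy]-1-hydroxyethyl]-2,3-dihydro-1-benzofuran-5-yl}ethyl (2Z)-2-methylbut-2-enoate
Product: 18 (1R)-1-{(2S,3R)-3-[(tert-butyldimethylsilyl)oxy]-2-{[(tert-butyldiphenylsilyl)oxy]acetyl}-2,3-dihydro-1-benzofuran-5-yl}ethyl (2Z)-2-methylbut-2-enoate
Conditions: Dess–Martin periodinane, pyridine, CH2Cl2, 0 °C → rt
Reagents that add atoms: none
Why: Dess–Martin oxidation under buffered, non-basic conditions, so the α-centre C2 does not epimerise and the C3 silyloxy group is not eliminated; the 2S descriptor reflects only a change of CIP priorities, the geometry at C2 is unchanged.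

Step 11
Reactants: 18 (1R)-1-{(2S,3R)-3-[(tert-butyldimethylsilyl)oxy]-2-{[(tert-butyldiphenylsilyl)oxy]acetyl}-2,3-dihydro-1-benzofuran-5-yl}ethyl (2Z)-2-methylbut-2-enoate
Product: 19 (1R)-1-{(2R,3R)-3-[(tert-butyldimethylsilyl)oxy]-2-{3-[(tert-butyldiphenylsilyl)oxy]prop-1-en-2-yl}-2,3-dihydro-1-benzofuran-5-yl}ethyl (2Z)-2-methylbut-2-enoate
Conditions: Zn, CH2Br2, TiCl4 (pre-formed reagent), THF/CH2Cl2, 0 °C → rt
Reagents that add atoms: dibromomethane, BrCBr
Why: Takai–Lombardo methylenation; the geminal dimetallic methylene reagent is non-basic and oxophilic, so it should convert the ketone and leave both esters and the α-centre C2 alone.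

Step 12
Reactants: 19 (1R)-1-{(2R,3R)-3-[(tert-butyldimethylsilyl)oxy]-2-{3-[(tert-butyldiphenylsilyl)oxy]prop-1-en-2-yl}-2,3-dihydro-1-benzofuran-5-yl}ethyl (2Z)-2-methylbut-2-enoate
Product: 20 (1R)-1-[(2R,3R)-2-{3-[(tert-butyldiphenylsilyl)oxy]prop-1-en-2-yl}-3-hydroxy-2,3-dihydro-1-benzofuran-5-yl]ethyl (2Z)-2-methylbut-2-enoate
Conditions: 40% aq. HF/MeCN (1:19), 0 °C → rt, monitored; NaHCO3
Reagents that add atoms: none
Why: Under acidic fluoride a dimethyl-tert-butylsilyl ether is cleaved much faster than a diphenyl-tert-butylsilyl ether, which should outweigh the steric shielding of the C3 ether. The O–Si bond breaks and not the C3–O bond, so C3 keeps its configuration.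

Step 13
Reactants: 20 (1R)-1-[(2R,3R)-2-{3-[(tert-butyldiphenylsilyl)oxy]prop-1-en-2-yl}-3-hydroxy-2,3-dihydro-1-benzofuran-5-yl]ethyl (2Z)-2-methylbut-2-enoate
Product: 21 (1R)-1-[(2R,3R)-3-(acetyloxy)-2-{3-[(tert-butyldiphenylsilyl)oxy]prop-1-en-2-yl}-2,3-dihydro-1-benzofuran-5-yl]ethyl (2Z)-2-methylbut-2-enoate
Conditions: Ac2O, pyridine, DMAP (cat.), CH2Cl2, 0 °C → rt
Reagents that add atoms: acetic anhydride, CC(=O)OC(C)=O
Why: Standard O-acetylation of the only free hydroxyl; without a carbonyl group next to C2 there is no acidified C2–H, so elimination of the new acetate is not expected under these conditions.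

Step 14
Reactants: 21 (1R)-1-[(2R,3R)-3-(acetyloxy)-2-{3-[(tert-butyldiphenylsilyl)oxy]prop-1-en-2-yl}-2,3-dihydro-1-benzofuran-5-yl]ethyl (2Z)-2-methylbut-2-enoate
Product: 22 (1R)-1-[(2R,3R)-3-(acetyloxy)-2-(3-hydroxyprop-1-en-2-yl)-2,3-dihydro-1-benzofuran-5-yl]ethyl (2Z)-2-methylbut-2-enoate
Conditions: TBAF, AcOH (1:1), THF, 0 °C → rt
Reagents that add atoms: none
Why: Fluoride-induced desilylation of the primary allylic ether; the acetic acid buffer keeps the medium from cleaving or migrating the C3 acetate and from touching the angelate.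

Step 15
Reactants: 22 (1R)-1-[(2R,3R)-3-(acetyloxy)-2-(3-hydroxyprop-1-en-2-yl)-2,3-dihydro-1-benzofuran-5-yl]ethyl (2Z)-2-methylbut-2-enoate
Product: 23 (1R)-1-[(2R,3R)-3-(acetyloxy)-2-(3-oxoprop-1-en-2-yl)-2,3-dihydro-1-benzofuran-5-yl]ethyl (2Z)-2-methylbut-2-enoate
Conditions: Dess–Martin periodinane, pyridine, CH2Cl2, 0 °C; rapid chromatography on neutral silica
Reagents that add atoms: none
Why: Dess–Martin oxidation of the primary allylic alcohol stops at the enal and runs without strong acid or base, so the C3 acetate should stay in place and the cis (2R,3R) ring keeps its configuration.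

## Compound list

1 | 2,3:5,6-di-O-isopropylidene-α-D-mannofuranose | CC1(C)OC[C@@H](O1)[C@H]2O[C@H](O)[C@H]3OC(C)(C)O[C@@H]23 | starting material
2 | 2,3:5,6-di-O-isopropylidene-α-D-mannofuranosyl chloride | CC1(C)OC[C@@H](O1)[C@H]2O[C@H](Cl)[C@H]3OC(C)(C)O[C@@H]23 | intermediate
3 | 1,4-anhydro-2-deoxy-5,6-O-isopropylidene-D-arabino-hex-1-enitol | CC1(C)OC[C@@H](O1)[C@H]2OC=C[C@H]2O | intermediate
4 | 1,4-anhydro-3-O-(tert-butyldimethylsilyl)-2-deoxy-5,6-O-isopropylidene-D-arabino-hex-1-enitol | CC1(C)OC[C@@H](O1)[C@H]2OC=C[C@H]2O[Si](C)(C)C(C)(C)C | intermediate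
5 | vinyl bromide | C=CBr | starting material
6 | 1-lithio derivative of 4 (lithium on C1 of the glycal) | CC1(C)OC[C@@H](O1)[C@H]2OC([Li])=C[C@H]2O[Si](C)(C)C(C)(C)C | intermediate (not isolated)
7 | glycal-1-ylzinc chloride derived from 4 | CC1(C)OC[C@@H](O1)[C@H]2OC([Zn]Cl)=C[C@H]2O[Si](C)(C)C(C)(C)C | intermediate (not isolated)
8 | 1,4-anhydro-3-O-(tert-butyldimethylsilyl)-2-deoxy-5,6-O-isopropylidene-1-C-vinyl-D-arabino-hex-1-enitol | CC1(C)OC[C@@H](O1)[C@H]2OC(C=C)=C[C@H]2O[Si](C)(C)C(C)(C)C | intermediate
9 | but-3-yn-2-one | CC(=O)C#C | starting material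
10 | 1-{(2R,3R)-3-[(tert-butyldimethylsilyl)oxy]-2-[(4R)-2,2-dimethyl-1,3-dioxolan-4-yl]-2,3,3a,6-tetrahydro-1-benzofuran-5-yl}ethan-1-one (C3a unassigned) | CC1(C)OC[C@@H](O1)[C@H]2OC3=CCC(C(C)=O)=CC3[C@H]2O[Si](C)(C)C(C)(C)C | intermediate (not isolated)
11 | 1-{(2R,3R)-3-[(tert-butyldimethylsilyl)oxy]-2-[(4R)-2,2-dimethyl-1,3-dioxolan-4-yl]-2,3-dihydro-1-benzofuran-5-yl}ethan-1-one | CC1(C)OC[C@@H](O1)[C@H]3Oc2ccc(C(C)=O)cc2[C@H]3O[Si](C)(C)C(C)(C)C | intermediate
12 | (1R)-1-{(2R,3R)-3-[(tert-butyldimethylsilyl)oxy]-2-[(4R)-2,2-dimethyl-1,3-dioxolan-4-yl]-2,3-dihydro-1-benzofuran-5-yl}ethan-1-ol | CC1(C)OC[C@@H](O1)[C@H]3Oc2ccc([C@@H](C)O)cc2[C@H]3O[Si](C)(C)C(C)(C)C | intermediate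
13 | angelic acid, (2Z)-2-methylbut-2-enoic acid | C/C=C(/C)C(=O)O | starting material
14 | (2Z)-2-methylbut-2-enoic 2,4,6-trichlorobenzoic anhydride | C/C=C(/C)C(=O)OC(=O)c1c(Cl)cc(Cl)cc1Cl | intermediate (not isolated)
15 | (1R)-1-{(2R,3R)-3-[(tert-butyldimethylsilyl)oxy]-2-[(4R)-2,2-dimethyl-1,3-dioxolan-4-yl]-2,3-dihydro-1-benzofuran-5-yl}ethyl (2Z)-2-methylbut-2-enoate | CC1(C)OC[C@@H](O1)[C@H]3Oc2ccc([C@@H](C)OC(=O)/C(C)=C\C)cc2[C@H]3O[Si](C)(C)C(C)(C)C | intermediate
16 | (1R)-1-{(2R,3R)-3-[(tert-butyldimethylsilyl)oxy]-2-[(1R)-1,2-dihydroxyethyl]-2,3-dihydro-1-benzofuran-5-yl}ethyl (2Z)-2-methylbut-2-enoate | OC[C@@H](O)[C@H]3Oc2ccc([C@@H](C)OC(=O)/C(C)=C\C)cc2[C@H]3O[Si](C)(C)C(C)(C)C | intermediate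
17 | (1R)-1-{(2R,3R)-3-[(tert-butyldimethylsilyl)oxy]-2-[(1R)-2-[(tert-butyldiphenylsilyl)oxy]-1-hydroxyethyl]-2,3-dihydro-1-benzofuran-5-yl}ethyl (2Z)-2-methylbut-2-enoate | CC(C)(C)[Si](c1ccccc1)(c1ccccc1)OC[C@@H](O)[C@H]3Oc2ccc([C@@H](C)OC(=O)/C(C)=C\C)cc2[C@H]3O[Si](C)(C)C(C)(C)C | intermediate
18 | (1R)-1-{(2S,3R)-3-[(tert-butyldimethylsilyl)oxy]-2-{[(tert-butyldiphenylsilyl)oxy]acetyl}-2,3-dihydro-1-benzofuran-5-yl}ethyl (2Z)-2-methylbut-2-enoate | CC(C)(C)[Si](c1ccccc1)(c1ccccc1)OCC(=O)[C@H]3Oc2ccc([C@@H](C)OC(=O)/C(C)=C\C)cc2[C@H]3O[Si](C)(C)C(C)(C)C | intermediate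
19 | (1R)-1-{(2R,3R)-3-[(tert-butyldimethylsilyl)oxy]-2-{3-[(tert-butyldiphenylsilyl)oxy]prop-1-en-2-yl}-2,3-dihydro-1-benzofuran-5-yl}ethyl (2Z)-2-methylbut-2-enoate | CC(C)(C)[Si](c1ccccc1)(c1ccccc1)OCC(=C)[C@H]3Oc2ccc([C@@H](C)OC(=O)/C(C)=C\C)cc2[C@H]3O[Si](C)(C)C(C)(C)C | intermediate
20 | (1R)-1-[(2R,3R)-2-{3-[(tert-butyldiphenylsilyl)oxy]prop-1-en-2-yl}-3-hydroxy-2,3-dihydro-1-benzofuran-5-yl]ethyl (2Z)-2-methylbut-2-enoate | CC(C)(C)[Si](c1ccccc1)(c1ccccc1)OCC(=C)[C@H]3Oc2ccc([C@@H](C)OC(=O)/C(C)=C\C)cc2[C@H]3O | intermediate
21 | (1R)-1-[(2R,3R)-3-(acetyloxy)-2-{3-[(tert-butyldiphenylsilyl)oxy]prop-1-en-2-yl}-2,3-dihydro-1-benzofuran-5-yl]ethyl (2Z)-2-methylbut-2-enoate | CC(C)(C)[Si](c1ccccc1)(c1ccccc1)OCC(=C)[C@H]3Oc2ccc([C@@H](C)OC(=O)/C(C)=C\C)cc2[C@H]3OC(C)=O | intermediate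
22 | (1R)-1-[(2R,3R)-3-(acetyloxy)-2-(3-hydroxyprop-1-en-2-yl)-2,3-dihydro-1-benzofuran-5-yl]ethyl (2Z)-2-methylbut-2-enoate | OCC(=C)[C@H]3Oc2ccc([C@@H](C)OC(=O)/C(C)=C\C)cc2[C@H]3OC(C)=O | intermediate
23 | (1R)-1-[(2R,3R)-3-(acetyloxy)-2-(3-oxoprop-1-en-2-yl)-2,3-dihydro-1-benzofuran-5-yl]ethyl (2Z)-2-methylbut-2-enoate | C=C(C=O)[C@H]1Oc2ccc([C@@H](C)OC(=O)/C(C)=C\C)cc2[C@H]1OC(C)=O | target

## Step count and least certain steps

Total: 15 steps. Longest linear sequence: 15 steps, from 1 to 23; compounds 5, 9 and 13 are bought and enter in steps 4, 5 and 7.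

**Key step (step 5).** The most likely failure is loss of the C3 silyloxy group. It can happen by ionisation of the allylic C3–O bond of 8 on heating, or by eliminative aromatisation of 10, in which silanol is lost instead of two hydrogens. Erosion of regiocontrol is a lesser risk. The fallback sets out from 8 and changes the dienophile from an alkyne to an alkene. Methyl vinyl ketone in toluene at 60 to 80 °C should give the cyclohexene adduct 1-{(2R,3R)-3-[(tert-butyldimethylsilyl)oxy]-2-[(4R)-2,2-dimethyl-1,3-dioxolan-4-yl]-2,3,3a,4,5,6-hexahydro-1-benzofuran-5-yl}ethan-1-one F1 with the same para orientation. F1 cannot aromatise by a single elimination and can be isolated. Twofold dehydrogenation with DDQ (2.2 equiv, warm dioxane) would then return to the route at 11.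

**Step 12.** The most likely failure is incomplete discrimination between the two silyl ethers: the primary ether is lost as well, or the hindered C3 ether reacts so slowly that the benzylic C–O bonds begin to ionise. The fallback sets out from 19 and gives up the selective cleavage. Both silyl groups are removed with HF·pyridine in THF to give the diol (1R)-1-[(2R,3R)-3-hydroxy-2-(3-hydroxyprop-1-en-2-yl)-2,3-dihydro-1-benzofuran-5-yl]ethyl (2Z)-2-methylbut-2-enoate F2. The primary allylic hydroxyl is silylated again (TBSCl, imidazole, CH2Cl2, −20 °C) to the mono-silyl ether F3, in which only C3 carries a free hydroxyl. Acetylation (Ac2O, pyridine, DMAP) gives the C3 acetate F4. Cleavage of the primary silyl ether with HF·pyridine and pyridine in THF comes back to the route at 22.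

**Step 11.** The most likely failure is epimerisation at C2 or β-elimination of the C3 silyloxy group from the α-aryloxy ketone under Lewis acidic conditions, or low conversion of the hindered, chelating ketone. The fallback sets out from 18 and replaces the carbenoid by a nucleophilic addition. Me3SiCH2MgCl with CeCl3 in THF at −78 °C should add to the ketone only and give the tertiary β-hydroxysilane F5. Peterson elimination with KN(SiMe3)2 in THF (−78 → 0 °C) then comes back at 19.

**Step 7.** The most likely failure is isomerisation of the Z double bond to the tiglate during activation and heating. The fallback sets out from 12 and builds the double bond on the ester. Esterification with 2-[bis(2,2,2-trifluoroethoxy)phosphoryl]propanoic acid (DCC, DMAP, CH2Cl2) gives the phosphonopropanoate F6. Still–Gennari olefination with acetaldehyde (KN(SiMe3)2, 18-crown-6, THF, −78 °C) should give the Z alkene and comes back at 15.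

**Step 4.** The most likely failures are competing deprotonation of the Si–CH3 groups by tBuLi, slow coupling of the hindered α-alkoxyalkenylzinc, and decomposition of the acid-sensitive diene on isolation. The fallback sets out from 4 and replaces the cross-coupling by a carbonyl olefination. The lithio compound 6 is quenched with DMF to give the conjugated aldehyde (4R,5R)-4-[(tert-butyldimethylsilyl)oxy]-5-[(4R)-2,2-dimethyl-1,3-dioxolan-4-yl]-4,5-dihydrofuran-2-carbaldehyde F7, which is more robust than 8. Wittig methylenation (Ph3P=CH2, THF, −78 → 0 °C) then comes back at 8, made immediately before the cycloaddition.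

## Further compounds

F1 | step 5 | 1-{(2R,3R)-3-[(tert-butyldimethylsilyl)oxy]-2-[(4R)-2,2-dimethyl-1,3-dioxolan-4-yl]-2,3,3a,4,5,6-hexahydro-1-benzofuran-5-yl}ethan-1-one (C3a and C5 unassigned) | CC1(C)OC[C@@H](O1)[C@H]2OC3=CCC(C(C)=O)CC3[C@H]2O[Si](C)(C)C(C)(C)C
F2 | step 12 | (1R)-1-[(2R,3R)-3-hydroxy-2-(3-hydroxyprop-1-en-2-yl)-2,3-dihydro-1-benzofuran-5-yl]ethyl (2Z)-2-methylbut-2-enoate | OCC(=C)[C@H]3Oc2ccc([C@@H](C)OC(=O)/C(C)=C\C)cc2[C@H]3O
F3 | step 12 | (1R)-1-[(2R,3R)-2-{3-[(tert-butyldimethylsilyl)oxy]prop-1-en-2-yl}-3-hydroxy-2,3-dihydro-1-benzofuran-5-yl]ethyl (2Z)-2-methylbut-2-enoate | CC(C)(C)[Si](C)(C)OCC(=C)[C@H]3Oc2ccc([C@@H](C)OC(=O)/C(C)=C\C)cc2[C@H]3O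
F4 | step 12 | (1R)-1-[(2R,3R)-3-(acetyloxy)-2-{3-[(tert-butyldimethylsilyl)oxy]prop-1-en-2-yl}-2,3-dihydro-1-benzofuran-5-yl]ethyl (2Z)-2-methylbut-2-enoate | CC(C)(C)[Si](C)(C)OCC(=C)[C@H]3Oc2ccc([C@@H](C)OC(=O)/C(C)=C\C)cc2[C@H]3OC(C)=O
F5 | step 11 | β-hydroxysilane from addition of a (trimethylsilyl)methyl group to the ketone carbonyl of 18 (new carbinol centre unassigned, ring configuration as in 18) | CC(C)(C)[Si](c1ccccc1)(c1ccccc1)OCC(O)(C[Si](C)(C)C)[C@H]3Oc2ccc([C@@H](C)OC(=O)/C(C)=C\C)cc2[C@H]3O[Si](C)(C)C(C)(C)C
F6 | step 7 | (1R)-1-{(2R,3R)-3-[(tert-butyldimethylsilyl)oxy]-2-[(4R)-2,2-dimethyl-1,3-dioxolan-4-yl]-2,3-dihydro-1-benzofuran-5-yl}ethyl 2-[bis(2,2,2-trifluoroethoxy)phosphoryl]propanoate (phosphonate α-carbon unassigned) | CC1(C)OC[C@@H](O1)[C@H]3Oc2ccc([C@@H](C)OC(=O)C(C)P(=O)(OCC(F)(F)F)OCC(F)(F)F)cc2[C@H]3O[Si](C)(C)C(C)(C)C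
F7 | step 4 | (4R,5R)-4-[(tert-butyldimethylsilyl)oxy]-5-[(4R)-2,2-dimethyl-1,3-dioxolan-4-yl]-4,5-dihydrofuran-2-carbaldehyde | CC1(C)OC[C@@H](O1)[C@H]2OC(C=O)=C[C@H]2O[Si](C)(C)C(C)(C)C
A1 | alternative 1 | (3R)-5-bromo-2,3-dihydro-1-benzofuran-3-yl 2-diazo-2-(diethoxyphosphoryl)acetate | CCOP(=O)(OCC)C(=[N+]=[N-])C(=O)O[C@H]1COc2ccc(Br)cc21
A2 | alternative 1 | cis-fused α-(diethoxyphosphoryl)-γ-lactone bridging C2 and the C3 oxygen of (2S,3R)-5-bromo-2,3-dihydro-1-benzofuran (phosphonate-bearing carbon unassigned) | CCOP(=O)(OCC)C4[C@H]1Oc2ccc(Br)cc2[C@H]1OC4=O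
A3 | alternative 2 | 5-bromo-2-(propa-1,2-dien-1-yloxy)benzaldehyde | C=C=COc1ccc(Br)cc1C=O
A4 | alternative 2 | (2R,3R)-5-bromo-2-[1-(4,4,5,5-tetramethyl-1,3,2-dioxaborolan-2-yl)ethenyl]-2,3-dihydro-1-benzofuran-3-ol | CC1(C)OB(OC1(C)C)C(=C)[C@H]3Oc2ccc(Br)cc2[C@H]3O
A5 | alternative 3 | (3R,4R)-6-acetyl-3-hydroxy-2,2-dimethyl-3,4-dihydro-2H-chromen-4-yl acetate | CC(=O)O[C@@H]1c2cc(C(C)=O)ccc2OC(C)(C)[C@@H]1O
A6 | alternative 3 | (2R,3R)-5-acetyl-2-(prop-1-en-2-yl)-2,3-dihydro-1-benzofuran-3-yl acetate | C=C(C)[C@H]1Oc2ccc(C(C)=O)cc2[C@H]1OC(C)=O
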